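**Retrosynthetic overview**
1. The tetronic acid is the only ring of the target and is closed last. It is opened at the lactone C–O bond to an acyclic tricarbonyl methyl ester that carries the glycerate diol as an acetonide.
2. The tricarbonyl ester is cut at C3–C(acyl), giving the magnesium enolate of a glycerate-derived β-keto ester and (S)-14-methylhexadecanoyl chloride.
3. Key disconnection: the unactivated mid-chain C6–C7 bond of the anteiso acid. It is made by nickel-hydride radical hydroalkylation of unprotected hex-5-enoic acid with the primary radical from (S)-1-bromo-8-methyldecane.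
4. The bromide comes from (S)-2-methylbutylmagnesium bromide (source of C14) and 1,6-dibromohexane. The β-keto ester comes from methyl (S)-glycerate (source of C5) and methyl acetate by a Claisen condensation.
5. Ring order: temporary dioxolane first, tetronic acid ring last.

Assumption: the acyltetronic acid is written as its 4-hydroxy enol tautomer and all tautomers count as one compound. Chain positions C1–C16 are counted from the acyl carbonyl.

**Step 1**
Reactants: 1 (S)-1-bromo-2-methylbutane; 2 1,6-dibromohexane
Product: 4 (S)-1-bromo-8-methyldecane, via (S)-2-methylbutylmagnesium bromide 3 (not isolated)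
Conditions: Mg, THF, 40 °C; then 2 (3 equiv), Li2CuCl4 (3 mol%), THF, −10 °C → rt; chromatography (hexanes)
Reagents that add atoms: none
Why: Kochi-type copper-catalysed sp3–sp3 Kumada coupling of a primary Grignard reagent with a primary bromide, in which the threefold excess of 2 holds the reaction at mono-substitution and the stereocentre, beta to magnesium, is never touched.

**Step 2 (key step)**
Reactants: 4 (S)-1-bromo-8-methyldecane; 5 hex-5-enoic acid
Product: 8 (S)-14-methylhexadecanoic acid, via sodium hex-5-enoate 6 (not isolated), via sodium (S)-14-methylhexadecanoate 7 (not isolated)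
Conditions: 5 (2 equiv), Na2CO3 (4 equiv), DMA, rt, 30 min; then 4, NiBr2·diglyme (10 mol%), 4,4'-di-tert-butyl-2,2'-bipyridine (12 mol%), (EtO)2MeSiH (3 equiv), NaI (20 mol%), 30 °C; then 1 M HCl
Reagents that add atoms: none
Why: Nickel-hydride reductive olefin hydroalkylation (radical cross-coupling), in which the ligated Ni–H adds anti-Markovnikov to the terminal alkene of 6, monovalent nickel abstracts bromine from 4 to release the free primary C7 radical, and capture of that radical at the alkylnickel followed by reductive elimination from trivalent nickel forges C6–C7, with the C14 stereocentre seven carbons from the radical site and therefore retained.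

**Step 3**
Reactants: 9 methyl (S)-2,3-dihydroxypropanoate
Product: 10 methyl (S)-2,2-dimethyl-1,3-dioxolane-4-carboxylate
Conditions: Me2C(OMe)2, TsOH·H2O (2 mol%), acetone, rt
Reagents that add atoms: 2,2-dimethoxypropane, COC(C)(C)OC
Why: Acid-catalysed transketalisation (acetonide formation) of the 1,2-diol, in which no bond to the stereocentre is broken.

**Step 4**
Reactants: 10 methyl (S)-2,2-dimethyl-1,3-dioxolane-4-carboxylate; 11 methyl acetate
Product: 14 methyl 3-[(4S)-2,2-dimethyl-1,3-dioxolan-4-yl]-3-oxopropanoate, via lithium enolate of methyl acetate 12 (not isolated), via lithium enolate of the keto ester 13 (not isolated)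
Conditions: 11, LiN(iPr)2 (2.4 equiv each), THF, −78 °C; then 10, −78 → −40 °C; AcOH quench
Reagents that add atoms: none
Why: Crossed Claisen condensation, in which the small ester enolate adds to the ester carbonyl of 10 faster than it removes the ring C4–H at low temperature and the product is stored at once as enolate 13, which shields the α-alkoxy stereocentre from epimerisation.

**Step 5**
Reactants: 8 (S)-14-methylhexadecanoic acid; 14 methyl 3-[(4S)-2,2-dimethyl-1,3-dioxolan-4-yl]-3-oxopropanoate
Product: 19 (5S)-4-hydroxy-5-(hydroxymethyl)-3-[(14S)-14-methylhexadecanoyl]furan-2(5H)-one, via (S)-14-methylhexadecanoyl chloride 15 (not isolated), via chloromagnesium enolate of the keto ester 16 (not isolated), via acetonide tricarbonyl ester 17 (not isolated), via diol tricarbonyl ester 18 (not isolated)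
Conditions: 8, (COCl)2, DMF (cat.), CH2Cl2, 0 °C → rt, evaporate; 14 (1.1 equiv), MgCl2, pyridine, CH2Cl2, 0 °C, then 15, 0 °C → rt; cold 1 M HCl wash; THF–2 M HCl (3:1), 45 °C
Reagents that add atoms: none
Why: Rathke-type magnesium-enolate C-acylation followed by aqueous-acid acetonide cleavage and 5-exo-trig lactonisation of the secondary hydroxyl onto the methyl ester (the classical C-acylation/lactonisation route to 3-acyltetronic acids), where hemiketal or furanone formation at the chain ketone stays reversible in aqueous acid while loss of methanol to the hydrogen-bonded acyltetronic acid is the sink, and C5 stays (S) because none of its bonds is broken.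

**Compound list**
1 | (S)-1-bromo-2-methylbutane | CC[C@H](C)CBr | starting material
2 | 1,6-dibromohexane | BrCCCCCCBr | starting material
3 | (S)-2-methylbutylmagnesium bromide | CC[C@H](C)C[Mg]Br | intermediate
4 | (S)-1-bromo-8-methyldecane | CC[C@H](C)CCCCCCCBr | intermediate
5 | hex-5-enoic acid | C=CCCCC(=O)O | starting material
6 | sodium hex-5-enoate | C=CCCCC(=O)[O-].[Na+] | intermediate
7 | sodium (S)-14-methylhexadecanoate | CC[C@H](C)CCCCCCCCCCCCC(=O)[O-].[Na+] | intermediate
8 | (S)-14-methylhexadecanoic acid | CC[C@H](C)CCCCCCCCCCCCC(=O)O | intermediate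
9 | methyl (S)-2,3-dihydroxypropanoate (methyl L-glycerate) | COC(=O)[C@@H](O)CO | starting material
10 | methyl (S)-2,2-dimethyl-1,3-dioxolane-4-carboxylate | COC(=O)[C@@H]1COC(C)(C)O1 | intermediate
11 | methyl acetate | COC(C)=O | starting material
12 | lithium 1-methoxyethen-1-olate | [Li+].[O-]C(=C)OC | intermediate
13 | lithium enolate of 14 | [Li+].COC(=O)C=C([O-])[C@@H]1COC(C)(C)O1 | intermediate
14 | methyl 3-[(4S)-2,2-dimethyl-1,3-dioxolan-4-yl]-3-oxopropanoate | COC(=O)CC(=O)[C@@H]1COC(C)(C)O1 | intermediate
15 | (S)-14-methylhexadecanoyl chloride | CC[C@H](C)CCCCCCCCCCCCC(=O)Cl | intermediate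
16 | chloromagnesium enolate of 14 | COC(=O)C=C(O[Mg]Cl)[C@@H]1COC(C)(C)O1 | intermediate
17 | methyl (16S)-2-[(4S)-2,2-dimethyl-1,3-dioxolane-4-carbonyl]-16-methyl-3-oxooctadecanoate (keto/enol mixture, C2 labile) | CC[C@H](C)CCCCCCCCCCCCC(=O)C(C(=O)OC)C(=O)[C@@H]1COC(C)(C)O1 | intermediate
18 | methyl (16S)-2-[(2S)-2,3-dihydroxypropanoyl]-16-methyl-3-oxooctadecanoate (C2 labile) | CC[C@H](C)CCCCCCCCCCCCC(=O)C(C(=O)OC)C(=O)[C@@H](O)CO | intermediate
19 | (5S)-4-hydroxy-5-(hydroxymethyl)-3-[(14S)-14-methylhexadecanoyl]furan-2(5H)-one | CC[C@H](C)CCCCCCCCCCCCC(=O)C1=C(O)[C@H](CO)OC1=O | target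

**Total step count:** 5. **Longest linear sequence:** 3 steps (1 → 2 → 5, or 3 → 4 → 5).

**Steps most likely to fail**

Step 2. The risks are hydrodebromination of 4, O-alkylation of carboxylate 6 by 4, poor solubility of 6, and nickel-hydride isomerisation of the alkene. The fallback moves the radical bond from C6–C7 to the polarity-matched C3–C4 position. It sets out from 4. CH2=CHCH2MgBr with Li2CuCl4 in THF gives (S)-11-methyltridec-1-ene F1. Anti-Markovnikov radical addition of HBr, initiated by dibenzoyl peroxide, gives (S)-1-bromo-11-methyltridecane F2. A Giese addition of the derived primary radical to acrylic acid ((Me3Si)3SiH, AIBN, toluene, 80 °C) comes back to the route at 8.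

Step 5. The risks are O-acylation in place of C-acylation, and closure of the freed hydroxyl onto the chain ketone (furanone) or of the primary hydroxyl onto the ester (six-membered lactone). The fallback is a Lacey–Dieckmann closure, in which the ring C–C bond is made last and the ring size is fixed by the ester linkage. It sets out from 9 and 15.
- TBSCl and imidazole silylate the primary hydroxyl of 9 to give methyl (S)-3-(tert-butyldimethylsilyloxy)-2-hydroxypropanoate F3.
- KO2CCH2CO2Me, MgCl2 and Et3N in MeCN homologate 15 to methyl (S)-16-methyl-3-oxooctadecanoate F4.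
- DMAP-catalysed transesterification of F4 with F3 in refluxing toluene gives methyl (2S)-3-(tert-butyldimethylsilyloxy)-2-[(16S)-16-methyl-3-oxooctadecanoyl]oxypropanoate F5.
- Bu4NF in THF first closes the ring to (5S)-5-(tert-butyldimethylsilyloxymethyl)-4-hydroxy-3-[(14S)-14-methylhexadecanoyl]furan-2(5H)-one F6. It then removes the silyl group, and after an acid wash the sequence comes back to the route at 19.

Step 4. The risks are deprotonation of 10 at C4, which leads to epimerisation or β-elimination, and self-condensation of 12. The fallback is a neutral decarboxylative Masamune–Brooks homologation in place of a strong-base Claisen. It sets out from 10.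
- LiOH in THF–water gives lithium (S)-2,2-dimethyl-1,3-dioxolane-4-carboxylate F7.
- Cold 1 M HCl to pH 3 gives (S)-2,2-dimethyl-1,3-dioxolane-4-carboxylic acid F8.
- Carbonyldiimidazole in THF gives [(4S)-2,2-dimethyl-1,3-dioxolan-4-yl](imidazol-1-yl)methanone F9.
- Mg(O2CCH2CO2Me)2 at rt, with loss of CO2, comes back to the route at 14.

**Further compounds**
F1 | step 2 | (S)-11-methyltridec-1-ene | CC[C@H](C)CCCCCCCCC=C
F2 | step 2 | (S)-1-bromo-11-methyltridecane | CC[C@H](C)CCCCCCCCCCBr
F3 | step 5 | methyl (S)-3-(tert-butyldimethylsilyloxy)-2-hydroxypropanoate | COC(=O)[C@@H](O)CO[Si](C)(C)C(C)(C)C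
F4 | step 5 | methyl (S)-16-methyl-3-oxooctadecanoate | CC[C@H](C)CCCCCCCCCCCCC(=O)CC(=O)OC
F5 | step 5 | methyl (2S)-3-(tert-butyldimethylsilyloxy)-2-[(16S)-16-methyl-3-oxooctadecanoyl]oxypropanoate | CC[C@H](C)CCCCCCCCCCCCC(=O)CC(=O)O[C@@H](CO[Si](C)(C)C(C)(C)C)C(=O)OC
F6 | step 5 | (5S)-5-(tert-butyldimethylsilyloxymethyl)-4-hydroxy-3-[(14S)-14-methylhexadecanoyl]furan-2(5H)-one | CC[C@H](C)CCCCCCCCCCCCC(=O)C1=C(O)[C@H](CO[Si](C)(C)C(C)(C)C)OC1=O
F7 | step 4 | lithium (S)-2,2-dimethyl-1,3-dioxolane-4-carboxylate | [Li+].[O-]C(=O)[C@@H]1COC(C)(C)O1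
F8 | step 4 | (S)-2,2-dimethyl-1,3-dioxolane-4-carboxylic acid | OC(=O)[C@@H]1COC(C)(C)O1
F9 | step 4 | [(4S)-2,2-dimethyl-1,3-dioxolan-4-yl](imidazol-1-yl)methanone | O=C(n1ccnc1)[C@@H]2COC(C)(C)O2
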